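**Retrosynthetic overview**
1. The two vinylogous-pyridone rings are formed last, together: butane-1,4-diamine joins two identical enaminone–ynenone monomers 13 by transamination and 6-endo N-cyclisation.
2. Monomer 13 comes from chloro-enaminone 7 and dienyne 12 by Sonogashira coupling at the vinylogous acyl chloride C4a–Cl; the second chlorine is the C5–Cl of the target.
3. Enaminone 7 comes from (S)-cyclohexenedione 6, made from the achiral, Cs-symmetric dichlorocyclopentenedione 4 by a catalytic enantioselective one-carbon ring expansion that distinguishes the two enantiotopic C=O groups and so fixes C7.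
4. Dione 4 comes from 2-methylcyclopentane-1,3-dione (acetoxylation, oxidative dichlorination); dienyne 12 comes from (S)-2-methylbutan-1-ol (oxidation/Wittig, then HWE enyne synthesis).
5. Ring order: carbocycle first (5 → 6 ring expansion), then both N-heterocycles in the final step.

Assumption: CIP analysis of the given SMILES gives 7S and 13S in both halves (azaphilone numbering C1–C13 is used below); the ligand enantiomer in step 3 is the one that homologates the pro-R carbonyl of 4, to be confirmed by screening (its antipode gives ent-6).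

**Step 1**
Reactants: 1 2-methylcyclopentane-1,3-dione
Product: 2 1-methyl-2,5-dioxocyclopentyl acetate
Conditions: Pb(OAc)4 (1.05 equiv), AcOH, rt, 3 h
Reagents that add atoms: lead tetraacetate CC(=O)O[Pb](OC(C)=O)(OC(C)=O)OC(C)=O
Why: Wessely-type α-acetoxylation, in which the enol of the 2-alkyl-1,3-dione is plumbylated at C2 and reductive C–O bond formation gives the tertiary acetate (2 is achiral, no stereocentre formed).

**Step 2**
Reactants: 2 1-methyl-2,5-dioxocyclopentyl acetate
Product: 4 3,4-dichloro-1-methyl-2,5-dioxocyclopent-3-en-1-yl acetate, via trichloro dione 3 (not isolated)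
Conditions: SO2Cl2 (3.1 equiv), AcOH, 50 °C; evaporate volatiles; NaOAc (1.5 equiv), AcOH, rt
Reagents that add atoms: sulfuryl chloride O=S(=O)(Cl)Cl
Why: Acid-catalysed enol α-chlorination of the two CH2 groups (C1 is blocked) can give only the 3,3,4-trichloride after three chlorinations, and E1cB dehydrochlorination of its acidic CHCl hydrogen gives the tetrasubstituted dichloro-enedione, which is achiral (Cs).

**Step 3**
Reactants: 4 3,4-dichloro-1-methyl-2,5-dioxocyclopent-3-en-1-yl acetate
Product: 6 (1S)-3,4-dichloro-1-methyl-2,6-dioxocyclohex-3-en-1-yl acetate, via C-silyl ketone 5 (not isolated)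
Conditions: TMSCHN2 (1.3 equiv), Sc(OTf)3 (10 mol %), chiral pipecolic-acid-derived N,N′-dioxide ligand (12 mol %), 4 Å MS, CH2Cl2, −78 → −40 °C; AcOH quench; 1 M HCl/THF, 0 °C
Reagents that add atoms: (trimethylsilyl)diazomethane C[Si](C)(C)C=[N+]=[N-]
Why: Proposed new method: a catalytic enantioselective desymmetrising Tiffeneau–Demjanov-type one-carbon ring expansion of a Cs-symmetric 2,2-disubstituted cyclopent-4-ene-1,3-dione, in which the chiral Sc(III) complex binds 4 two-point (one ketone O plus the acetate C=O) and exposes only the pro-R carbonyl to TMSCHN2, the diazonium betaine loses N2 with 1,2-shift of the sp2 C(Cl)= carbon (the other neighbour is quaternary, hindered and deactivated by OAc and the second acyl group), and the β-keto silane 5 (or its O-silyl dienol ether after 1,3-Brook shift, which also shields the new ketone from a second homologation) is protodesilylated on work-up; homologating one of two enantiotopic carbonyls makes the existing C(Me)(OAc) carbon stereogenic and sets C7 as S, while the two vinylic chlorines prevent racemisation of 6 through its vinylogous-acid tautomers and retard dipolar cycloaddition to the C=C; the closest known reaction types are Sc(OTf)3-catalysed diazoalkane homologation of cyclic ketones, chiral Lewis-acid-catalysed asymmetric (including desymmetrising) ring expansions of cycloalkanones with diazo compounds, and catalytic desymmetrisations of prochiral cyclopentene-1,3-diones.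

**Step 4**
Reactants: 6 (1S)-3,4-dichloro-1-methyl-2,6-dioxocyclohex-3-en-1-yl acetate
Product: 7 (1S)-3,4-dichloro-5-[(dimethylamino)methylidene]-1-methyl-2,6-dioxocyclohex-3-en-1-yl acetate
Conditions: Me2NCH(OMe)2 (1.1 equiv), CH2Cl2, 0 °C → rt, 1 h
Reagents that add atoms: N,N-dimethylformamide dimethyl acetal COC(OC)N(C)C
Why: Aminomethylenation of a cyclic 1,3-dione-type vinylogous acid at its only free nucleophilic carbon (C8a; the other terminus C5 carries Cl) installs C1 as a neutral push–pull enaminone and leaves the quaternary C7 centre untouched.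

**Step 5**
Reactants: 8 (S)-2-methylbutan-1-ol
Product: 10 (2E,4S)-2,4-dimethylhex-2-enal, via (S)-2-methylbutanal 9 (not isolated)
Conditions: TEMPO (10 mol %), PhI(OAc)2 (1.1 equiv), CH2Cl2, rt; then Ph3P=C(Me)CHO (1.2 equiv), PhMe, 80 °C
Reagents that add atoms: 2-(triphenylphosphoranylidene)propanal CC(C=O)=P(c1ccccc1)(c1ccccc1)c1ccccc1
Why: Tandem TEMPO oxidation/Wittig olefination with a stabilised ylide gives the (E)-trisubstituted enal, and using the epimerisable aldehyde 9 in situ preserves the chiral-pool C13 stereocentre.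

**Step 6**
Reactants: 10 (2E,4S)-2,4-dimethylhex-2-enal
Product: 12 (3E,5E,7S)-5,7-dimethylnona-3,5-dien-1-yne, via TMS dienyne 11 (not isolated)
Conditions: (EtO)2P(O)CH2C≡CTMS (1.3 equiv), LiHMDS (1.25 equiv), THF, −78 → 0 °C; then MeOH, K2CO3 (20 mol %), rt
Reagents that add atoms: diethyl [3-(trimethylsilyl)prop-2-yn-1-yl]phosphonate CCOP(=O)(CC#C[Si](C)(C)C)OCC
Why: Horner–Wadsworth–Emmons olefination with the pre-formed propargyl phosphonate anion gives the (E)-enyne (no free base touches the γ-stereocentre), and K2CO3/MeOH cleaves the C(sp)–Si bond.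

**Step 7**
Reactants: 7 (1S)-3,4-dichloro-5-[(dimethylamino)methylidene]-1-methyl-2,6-dioxocyclohex-3-en-1-yl acetate; 12 (3E,5E,7S)-5,7-dimethylnona-3,5-dien-1-yne
Product: 13 (1S)-3-chloro-5-[(dimethylamino)methylidene]-4-[(3E,5E,7S)-5,7-dimethylnona-3,5-dien-1-yn-1-yl]-1-methyl-2,6-dioxocyclohex-3-en-1-yl acetate
Conditions: PdCl2(PPh3)2 (5 mol %), CuI (5 mol %), iPr2NEt (2 equiv), THF, rt, Ar
Reagents that add atoms: none
Why: Sonogashira coupling is site-selective for the β-chloro-enone C4a–Cl (a vinylogous acyl chloride) over the α-chloro C5–Cl, which stays as the chlorine of the target; no stereocentre is affected.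

**Step 8**
Reactants: 13 (1S)-3-chloro-5-[(dimethylamino)methylidene]-4-[(3E,5E,7S)-5,7-dimethylnona-3,5-dien-1-yn-1-yl]-1-methyl-2,6-dioxocyclohex-3-en-1-yl acetate (2.05 equiv); 14 butane-1,4-diamine (1.0 equiv)
Product: 16 penazaphilone I, via bis-enaminone 15 (not isolated)
Conditions: EtOH–CH2Cl2 (1:1), rt, N2 sparge; then AgOTf (10 mol %), 40 °C
Reagents that add atoms: none
Why: Each primary amine displaces Me2NH from the push–pull aminomethylene group (enaminone transamination), and after E/Z equilibration the N–H adds 6-endo-dig to the Ag(I)-activated distal alkyne carbon (the electrophilic δ-position of the ynenone) to close both vinylogous 4-pyridone rings, the same ring-forming logic as amine-for-oxygen exchange in azaphilones, with C7 and C13 untouched.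

**Compound list**
1 | 2-methylcyclopentane-1,3-dione | CC1C(=O)CCC1=O | starting material
2 | 1-methyl-2,5-dioxocyclopentyl acetate | CC(=O)OC1(C)C(=O)CCC1=O | intermediate
3 | 3,3,4-trichloro-1-methyl-2,5-dioxocyclopentyl acetate (racemic diastereomer mixture, not isolated) | CC(=O)OC1(C)C(=O)C(Cl)C(Cl)(Cl)C1=O | intermediate
4 | 3,4-dichloro-1-methyl-2,5-dioxocyclopent-3-en-1-yl acetate (achiral) | CC(=O)OC1(C)C(=O)C(Cl)=C(Cl)C1=O | intermediate
5 | (1S)-3,4-dichloro-1-methyl-2,6-dioxo-5-(trimethylsilyl)cyclohex-3-en-1-yl acetate (C5 epimers, equilibrating with the O-silyl dienol ether, not isolated) | C[Si](C)(C)C1C(Cl)=C(Cl)C(=O)[C@@](C)(OC(C)=O)C1=O | intermediate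
6 | (1S)-3,4-dichloro-1-methyl-2,6-dioxocyclohex-3-en-1-yl acetate (vinylogous acid, drawn as diketo tautomer) | ClC1=C(Cl)C(=O)[C@@](C)(OC(C)=O)C(=O)C1 | intermediate
7 | (1S)-3,4-dichloro-5-[(dimethylamino)methylidene]-1-methyl-2,6-dioxocyclohex-3-en-1-yl acetate | CN(C)C=C1C(Cl)=C(Cl)C(=O)[C@@](C)(OC(C)=O)C1=O | intermediate
8 | (S)-2-methylbutan-1-ol | CC[C@H](C)CO | starting material
9 | (S)-2-methylbutanal (not isolated) | CC[C@H](C)C=O | intermediate
10 | (2E,4S)-2,4-dimethylhex-2-enal | CC[C@H](C)/C=C(C)/C=O | intermediate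
11 | trimethyl[(3E,5E,7S)-5,7-dimethylnona-3,5-dien-1-yn-1-yl]silane (not isolated) | C[Si](C)(C)C#C/C=C/C(C)=C/[C@@H](C)CC | intermediate
12 | (3E,5E,7S)-5,7-dimethylnona-3,5-dien-1-yne | C#C/C=C/C(C)=C/[C@@H](C)CC | intermediate
13 | (1S)-3-chloro-5-[(dimethylamino)methylidene]-4-[(3E,5E,7S)-5,7-dimethylnona-3,5-dien-1-yn-1-yl]-1-methyl-2,6-dioxocyclohex-3-en-1-yl acetate | CN(C)C=C1C(C#C/C=C/C(C)=C/[C@@H](C)CC)=C(Cl)C(=O)[C@@](C)(OC(C)=O)C1=O | intermediate
14 | butane-1,4-diamine | NCCCCN | starting material
15 | N,N′-butane-1,4-diyl bis-enaminone (each Me2N of 13 replaced by one NH of the diamine, not isolated) | N(CCCCNC=C1C(C#C/C=C/C(C)=C/[C@@H](C)CC)=C(Cl)C(=O)[C@@](C)(OC(C)=O)C1=O)C=C1C(C#C/C=C/C(C)=C/[C@@H](C)CC)=C(Cl)C(=O)[C@@](C)(OC(C)=O)C1=O | intermediate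
16 | penazaphilone I, 2,2′-(butane-1,4-diyl)bis[(7S)-7-acetoxy-5-chloro-3-((1E,3E,5S)-3,5-dimethylhepta-1,3-dien-1-yl)-7-methylisoquinoline-6,8(2H,7H)-dione] | CC[C@H](C)/C=C(C)/C=C/C1=CC2=C(Cl)C(=O)[C@@](C)(OC(C)=O)C(=O)C2=CN1CCCCN1C=C2C(=O)[C@](C)(OC(C)=O)C(=O)C(Cl)=C2C=C1/C=C/C(C)=C/[C@@H](C)CC | target

**Totals**
Total step count: 8. Longest linear sequence: 6 (steps 1, 2, 3, 4, 7, 8).

**Three steps most likely to fail**

Step 3 (the new ring expansion). Possible failures are low enantioselectivity, migration of the wrong carbon, or cycloaddition of the diazo compound to the C=C. The fallback uses known reactions, sets out from 4 and returns at 6. The enantiotopic carbonyls are first distinguished by a CBS reduction (Me-CBS 10 mol %, catecholborane, toluene, −78 °C), an established desymmetrisation of 2,2-disubstituted cyclopentene-1,3-diones. This gives (1R,5R)-3,4-dichloro-5-hydroxy-1-methyl-2-oxocyclopent-3-en-1-yl acetate F4 (carbinol configuration drawn for illustration; it is removed later), and the diastereomer whose reduced carbonyl is the future C6 is separated by chromatography. Silylation (TBSOTf, 2,6-lutidine) gives the TBS ether F5. A conventional achiral BF3·OEt2-promoted TMSCHN2 homologation of the single remaining ketone then passes through the C-silyl ketone F6, which is protodesilylated on work-up to the ring-expanded silyl ether F7. HF·pyridine frees the alcohol F8, and Dess–Martin oxidation returns 6.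

Step 2 (one-pot trichlorination/dehydrochlorination). Possible failures are under- or over-chlorination. The fallback sets out from 2 and returns at 4, installing the alkene first and the chlorines afterwards. IBX (DMSO, 70 °C) dehydrogenates 2 to 1-methyl-2,5-dioxocyclopent-3-en-1-yl acetate F1. Cl2 (CH2Cl2, rt) adds across the C=C to give trans-3,4-dichloro-1-methyl-2,5-dioxocyclopentyl acetate F2, and NaOAc eliminates HCl to give 3-chloro-1-methyl-2,5-dioxocyclopent-3-en-1-yl acetate F3. A second Cl2 addition gives trichloride 3, and NaOAc again delivers 4.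

Step 8 (double transamination/N-cyclisation). Possible failures are incomplete second cyclisation or 5-exo closure. The fallback sets out from 13 and returns at 16 through the oxygen heterocycle. Aqueous AcOH/THF hydrolyses the dimethylaminomethylene group to (1S)-3-chloro-4-[(3E,5E,7S)-5,7-dimethylnona-3,5-dien-1-yn-1-yl]-5-(hydroxymethylidene)-1-methyl-2,6-dioxocyclohex-3-en-1-yl acetate F9. Au(OAc)3 (5 mol %, DCE, rt) effects 6-endo oxa-cycloisomerisation to (7S)-5-chloro-3-[(1E,3E,5S)-3,5-dimethylhepta-1,3-dien-1-yl]-7-methyl-6,8-dioxo-7,8-dihydro-6H-isochromen-7-yl acetate F10. This azaphilone is condensed with 0.5 equiv of 14 (CH2Cl2, rt), the established amine-for-oxygen exchange of azaphilones, to give 16.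

**Further compounds**
F1 | step 2 | 1-methyl-2,5-dioxocyclopent-3-en-1-yl acetate | CC(=O)OC1(C)C(=O)C=CC1=O
F2 | step 2 | trans-3,4-dichloro-1-methyl-2,5-dioxocyclopentyl acetate (racemic, one enantiomer drawn) | CC(=O)OC1(C)C(=O)[C@@H](Cl)[C@H](Cl)C1=O
F3 | step 2 | 3-chloro-1-methyl-2,5-dioxocyclopent-3-en-1-yl acetate (racemic) | CC(=O)OC1(C)C(=O)C=C(Cl)C1=O
F4 | step 3 | (1R,5R)-3,4-dichloro-5-hydroxy-1-methyl-2-oxocyclopent-3-en-1-yl acetate | ClC1=C(Cl)[C@H](O)[C@@](C)(OC(C)=O)C1=O
F5 | step 3 | tert-butyldimethylsilyl ether of F4 | ClC1=C(Cl)[C@H](O[Si](C)(C)C(C)(C)C)[C@@](C)(OC(C)=O)C1=O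
F6 | step 3 | C-silyl ketone from ring expansion of F5 (C–Si epimers, not isolated) | C[Si](C)(C)C1C(Cl)=C(Cl)[C@H](O[Si](C)(C)C(C)(C)C)[C@@](C)(OC(C)=O)C1=O
F7 | step 3 | 2-(tert-butyldimethylsilyloxy)-3,4-dichloro-1-methyl-6-oxocyclohex-3-en-1-yl acetate (configuration as in F5) | ClC1=C(Cl)[C@H](O[Si](C)(C)C(C)(C)C)[C@@](C)(OC(C)=O)C(=O)C1
F8 | step 3 | 3,4-dichloro-2-hydroxy-1-methyl-6-oxocyclohex-3-en-1-yl acetate (configuration as in F5) | ClC1=C(Cl)[C@H](O)[C@@](C)(OC(C)=O)C(=O)C1
F9 | step 8 | (1S)-3-chloro-4-[(3E,5E,7S)-5,7-dimethylnona-3,5-dien-1-yn-1-yl]-5-(hydroxymethylidene)-1-methyl-2,6-dioxocyclohex-3-en-1-yl acetate | OC=C1C(C#C/C=C/C(C)=C/[C@@H](C)CC)=C(Cl)C(=O)[C@@](C)(OC(C)=O)C1=O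
F10 | step 8 | (7S)-5-chloro-3-[(1E,3E,5S)-3,5-dimethylhepta-1,3-dien-1-yl]-7-methyl-6,8-dioxo-7,8-dihydro-6H-isochromen-7-yl acetate | CC[C@H](C)/C=C(C)/C=C/C1=CC2=C(Cl)C(=O)[C@@](C)(OC(C)=O)C(=O)C2=CO1
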